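Ring A is cut across C2–C3 and C4–C5 into an ynone and a 3-aryloxy-1-methoxy-1-silyloxybutadiene. The feature used is the meta pair of oxygens on C2 and C6 of ring A with the acyl-derived side-chain carbon on C3, next to C2. One Diels–Alder benzannulation builds ring A, puts the ketone ortho to the new C2 hydroxyl and para to C6, and delivers the crowded C6–O–C1' ether to ring B ready-made, because ring B sits on the diene oxygen. The precursor is a silyl ketene acetal diene carrying ring B as allyl ether and dioxolane. The ketone then sets the (R)-centre; C1 is carboxylated last.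

Key step: step 9

Remark on numbering and geometry: ring A is C1 (CO2H), C2 (OMe), C3 (side chain), C6 (O-aryl); ring B is C1' (ether oxygen), C2' (OH), C4' (CH3), C6' (CHO). The double-bond geometry of the ketene acetal in 10 is left open, because that carbon becomes the sp2 carbon C2 of ring A.

Step 1
Reactants: 1 2-methoxy-4-methylphenol (creosol)
Product: 2 2-hydroxy-3-methoxy-5-methylbenzaldehyde
Conditions: MgCl2, Et3N, (CH2O)n, MeCN, reflux; aq. HCl work-up
Reagents that add atoms: paraformaldehyde (formaldehyde units), C=O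
Why: Magnesium-mediated ortho-formylation (Casnati–Skattebøl) should deliver formaldehyde through the magnesium phenoxide to the only free ortho carbon, and a second formaldehyde oxidises the benzylic alkoxide to the aldehyde.

Step 2
Reactants: 2 2-hydroxy-3-methoxy-5-methylbenzaldehyde
Product: 3 2,3-dihydroxy-5-methylbenzaldehyde
Conditions: BBr3, CH2Cl2, −78 → 0 °C; then H2O
Reagents that add atoms: none
Why: Lewis-acid cleavage of the aryl methyl ether by BBr3 frees the second hydroxyl at a stage where the formyl group still tells the two oxygens apart.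

Step 3
Reactants: 3 2,3-dihydroxy-5-methylbenzaldehyde
Product: 5 3-(allyloxy)-2-hydroxy-5-methylbenzaldehyde, via disodium catecholate 4 (not isolated)
Conditions: NaH (2.2 equiv), DMSO, rt; then allyl bromide (1.0 equiv), rt; aq. HCl work-up
Reagents that add atoms: allyl bromide, C=CCBr
Why: Williamson etherification of the dianion should occur at the C3 phenoxide, which is the more nucleophilic oxygen because the C2 phenoxide is conjugated with and chelated to the formyl group.

Step 4
Reactants: 5 3-(allyloxy)-2-hydroxy-5-methylbenzaldehyde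
Product: 6 2-(allyloxy)-6-(1,3-dioxolan-2-yl)-4-methylphenol
Conditions: HOCH2CH2OH, p-TsOH (cat.), toluene, reflux, Dean–Stark
Reagents that add atoms: ethylene glycol, OCCO
Why: Acid-catalysed acetalisation with azeotropic removal of water masks the aldehyde before any carbanion chemistry, since a free ortho-formyl group would trap the ester carbanion of the next step as a chromene and would not survive the amide base of step 6.

Step 5
Reactants: 6 2-(allyloxy)-6-(1,3-dioxolan-2-yl)-4-methylphenol; 7 methyl but-2-ynoate
Product: 8 methyl (E)-3-[2-(allyloxy)-6-(1,3-dioxolan-2-yl)-4-methylphenoxy]but-2-enoate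
Conditions: Cs2CO3 (0.3 equiv), DMF, 50 °C
Reagents that add atoms: none
Why: Base-catalysed oxa-Michael addition of the caesium phenoxide to the β-carbon of the ynoate makes the future diaryl ether C–O bond on an unhindered sp carbon and should equilibrate to the (E)-enoate, although either isomer gives the same dienolate in step 6.

Step 6
Reactants: 8 methyl (E)-3-[2-(allyloxy)-6-(1,3-dioxolan-2-yl)-4-methylphenoxy]but-2-enoate
Product: 10 {[3-(2-(allyloxy)-6-(1,3-dioxolan-2-yl)-4-methylphenoxy)-1-methoxybuta-1,3-dien-1-yl]oxy}trimethylsilane, via lithium dienolate 9 (not isolated)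
Conditions: LiN(iPr)2 (LDA), THF, −78 °C; then Me3SiCl, −78 °C → rt; pentane, filtration, used crude
Reagents that add atoms: chlorotrimethylsilane, C[Si](C)(C)Cl
Why: Kinetic γ-deprotonation of the β-aryloxy enoate (the methyl group lies cis to the ester) gives the extended dienolate, which Me3SiCl traps on oxygen as the silyl ketene acetal, the standard way to 1-alkoxy-1-silyloxy-3-oxy dienes.

Step 7
Reactants: 11 3-methylbutanal; 12 ethynylmagnesium bromide
Product: 13 5-methylhex-1-yn-3-ol (racemic)
Conditions: THF, 0 °C → rt; aq. NH4Cl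
Reagents that add atoms: none
Why: Grignard 1,2-addition of the alkynyl nucleophile to the aldehyde is reliable, and the racemic carbinol centre is removed in the next step.

Step 8
Reactants: 13 5-methylhex-1-yn-3-ol (racemic)
Product: 14 5-methylhex-1-yn-3-one
Conditions: Dess–Martin periodinane, NaHCO3, CH2Cl2, 0 °C → rt
Reagents that add atoms: none
Why: Dess–Martin oxidation converts the secondary propargylic alcohol into the ynone under buffered, non-aqueous conditions that spare the terminal alkyne; the volatile product is used as a concentrated solution.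

Step 9
Reactants: 10 {[3-(2-(allyloxy)-6-(1,3-dioxolan-2-yl)-4-methylphenoxy)-1-methoxybuta-1,3-dien-1-yl]oxy}trimethylsilane; 14 5-methylhex-1-yn-3-one
Product: 16 1-{4-[2-(allyloxy)-6-(1,3-dioxolan-2-yl)-4-methylphenoxy]-2-hydroxyphenyl}-3-methylbutan-1-one, via cyclohexa-1,4-diene ketal cycloadduct 15 (not isolated)
Conditions: toluene, rt → 60 °C; then Bu4NF, AcOH, THF, 0 °C
Reagents that add atoms: none
Why: The electron-rich diene 10 and the ynone 14 should combine in a normal-electron-demand, asynchronous [4+2] cycloaddition in which the terminal CH2 of the diene (largest HOMO coefficient, pushed by the C3 aryloxy and the ketene acetal oxygens) bonds to the β-carbon of the ynone and the ketene acetal carbon bonds to the α-carbon, so that bonds C4–C5 and C2–C3 form and ring A closes as the six-membered cyclohexa-1,4-diene 15. Buffered fluoride then removes the silyl group, the mixed ketal collapses with loss of methanol, and the cyclohexadienone tautomerises to the hydrogen-bonded ortho-hydroxyaryl ketone 16. The closest known reaction type is the Diels–Alder benzannulation of 1-alkoxy-1-silyloxy-3-alkoxybuta-1,3-dienes with alkynyl ketones and esters to salicylate-type arenes, from which this diene differs only in the group on the C3 oxygen. No stereocenter is formed, since the ketal carbon of 15 becomes the sp2 carbon C2. The selectivity needed is regiochemical (acyl group ortho to the new hydroxyl and para to the aryloxy group) and is secured by the matched polarity of the two partners, while the allyl ether stays far below its Claisen temperature and the dioxolane meets no aqueous acid. Any anisole formed by loss of silanol in place of methanol would converge with 16 in step 10.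

Step 10
Reactants: 16 1-{4-[2-(allyloxy)-6-(1,3-dioxolan-2-yl)-4-methylphenoxy]-2-hydroxyphenyl}-3-methylbutan-1-one
Product: 17 1-{4-[2-(allyloxy)-6-(1,3-dioxolan-2-yl)-4-methylphenoxy]-2-methoxyphenyl}-3-methylbutan-1-one
Conditions: MeI, K2CO3, DMF, 40 °C
Reagents that add atoms: iodomethane, CI
Why: Williamson O-methylation of the only acidic hydroxyl should proceed once warm K2CO3 in DMF breaks the hydrogen bond to the ketone, and it installs the C2 methoxy group of ring A.

Step 11
Reactants: 17 1-{4-[2-(allyloxy)-6-(1,3-dioxolan-2-yl)-4-methylphenoxy]-2-methoxyphenyl}-3-methylbutan-1-one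
Product: 18 (1R)-1-{4-[2-(allyloxy)-6-(1,3-dioxolan-2-yl)-4-methylphenoxy]-2-methoxyphenyl}-3-methylbutan-1-ol
Conditions: RuCl[(R,R)-TsDPEN](p-cymene) (1 mol%), HCO2H–Et3N (1:1), DMF, 40 °C
Reagents that add atoms: none
Why: Noyori asymmetric transfer hydrogenation should deliver hydride from the ruthenium hydride to the Si face of the aryl alkyl ketone, because the aryl group sits next to the η6-arene of the (R,R)-catalyst in the six-membered transition state, which gives the (R)-carbinol in the same sense as for acetophenone; the near-neutral formate medium spares the dioxolane and the allyl ether.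

Step 12
Reactants: 18 (1R)-1-{4-[2-(allyloxy)-6-(1,3-dioxolan-2-yl)-4-methylphenoxy]-2-methoxyphenyl}-3-methylbutan-1-ol
Product: 20 2-[3-(allyloxy)-2-{3-methoxy-4-[(1R)-1-methoxy-3-methylbutyl]phenoxy}-5-methylphenyl]-1,3-dioxolane, via sodium alkoxide 19 (not isolated)
Conditions: NaH, THF, 0 °C; then MeI, 0 °C → rt
Reagents that add atoms: iodomethane, CI
Why: Williamson methylation of the sodium alkoxide forms the ether at oxygen without touching the C–O bond of the stereocenter, so the (R) configuration is retained.

Step 13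
Reactants: 20 2-[3-(allyloxy)-2-{3-methoxy-4-[(1R)-1-methoxy-3-methylbutyl]phenoxy}-5-methylphenyl]-1,3-dioxolane
Product: 21 3-(1,3-dioxolan-2-yl)-2-{3-methoxy-4-[(1R)-1-methoxy-3-methylbutyl]phenoxy}-5-methylphenol
Conditions: Pd(PPh3)4 (5 mol%), morpholine, THF, rt
Reagents that add atoms: none
Why: Tsuji–Trost deallylation, in which zerovalent palladium ionises the allyl aryl ether to a π-allyl complex that morpholine captures, frees the ring B phenol under neutral conditions and removes the allyl group before the alkyllithium step that it would not survive.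

Step 14
Reactants: 21 3-(1,3-dioxolan-2-yl)-2-{3-methoxy-4-[(1R)-1-methoxy-3-methylbutyl]phenoxy}-5-methylphenol
Product: 24 6-(2-formyl-6-hydroxy-4-methylphenoxy)-2-methoxy-3-[(1R)-1-methoxy-3-methylbutyl]benzoic acid, via C1-lithiated lithium phenoxide 22 (not isolated), via dioxolane-protected acid 23 (not isolated)
Conditions: n-BuLi (2.3 equiv), THF, −78 → 0 °C; then CO2, −78 °C → rt; then 1 M HCl, THF, rt
Reagents that add atoms: carbon dioxide, O=C=O; water, O
Why: Directed ortho-metalation should first form the ring B lithium phenoxide, which shuts ring B off, and then remove the C1 hydrogen, the only one flanked by two ether oxygens (OMe and O-aryl acting together), after which CO2 carboxylates the aryllithium and dilute acid frees the acid and hydrolyses the aryl dioxolane much faster than the benzylic methyl ether can ionise; the tertiary benzylic C–H of the stereocenter is far less acidic than C1–H and the dianion resists a further deprotonation.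

Compound list
1 | 2-methoxy-4-methylphenol (creosol) | COc1cc(C)ccc1O | starting material
2 | 2-hydroxy-3-methoxy-5-methylbenzaldehyde | COc1cc(C)cc(C=O)c1O | intermediate
3 | 2,3-dihydroxy-5-methylbenzaldehyde | Oc1cc(C)cc(C=O)c1O | intermediate
4 | disodium 3-formyl-5-methylbenzene-1,2-bis(olate) | [Na+].[Na+].[O-]c1cc(C)cc(C=O)c1[O-] | intermediate (not isolated)
5 | 3-(allyloxy)-2-hydroxy-5-methylbenzaldehyde | C=CCOc1cc(C)cc(C=O)c1O | intermediate
6 | 2-(allyloxy)-6-(1,3-dioxolan-2-yl)-4-methylphenol | C=CCOc1cc(C)cc(C2OCCO2)c1O | intermediate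
7 | methyl but-2-ynoate | CC#CC(=O)OC | starting material
8 | methyl (E)-3-[2-(allyloxy)-6-(1,3-dioxolan-2-yl)-4-methylphenoxy]but-2-enoate | C/C(Oc1c(OCC=C)cc(C)cc1C2OCCO2)=C\C(=O)OC | intermediate
9 | lithium 3-[2-(allyloxy)-6-(1,3-dioxolan-2-yl)-4-methylphenoxy]-1-methoxybuta-1,3-dien-1-olate | [Li+].[O-]C(OC)=CC(=C)Oc1c(OCC=C)cc(C)cc1C2OCCO2 | intermediate (not isolated)
10 | {[3-(2-(allyloxy)-6-(1,3-dioxolan-2-yl)-4-methylphenoxy)-1-methoxybuta-1,3-dien-1-yl]oxy}trimethylsilane | C=C(Oc1c(OCC=C)cc(C)cc1C2OCCO2)C=C(OC)O[Si](C)(C)C | intermediate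
11 | 3-methylbutanal | CC(C)CC=O | starting material
12 | ethynylmagnesium bromide | C#C[Mg]Br | starting material
13 | 5-methylhex-1-yn-3-ol (racemic) | C#CC(O)CC(C)C | intermediate
14 | 5-methylhex-1-yn-3-one | C#CC(=O)CC(C)C | intermediate
15 | 1-{4-[2-(allyloxy)-6-(1,3-dioxolan-2-yl)-4-methylphenoxy]-6-methoxy-6-(trimethylsilyloxy)cyclohexa-1,4-dien-1-yl}-3-methylbutan-1-one (racemic) | COC1(O[Si](C)(C)C)C=C(Oc2c(OCC=C)cc(C)cc2C3OCCO3)CC=C1C(=O)CC(C)C | intermediate (not isolated)
16 | 1-{4-[2-(allyloxy)-6-(1,3-dioxolan-2-yl)-4-methylphenoxy]-2-hydroxyphenyl}-3-methylbutan-1-one | CC(C)CC(=O)c1ccc(Oc2c(OCC=C)cc(C)cc2C3OCCO3)cc1O | intermediate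
17 | 1-{4-[2-(allyloxy)-6-(1,3-dioxolan-2-yl)-4-methylphenoxy]-2-methoxyphenyl}-3-methylbutan-1-one | CC(C)CC(=O)c1ccc(Oc2c(OCC=C)cc(C)cc2C3OCCO3)cc1OC | intermediate
18 | (1R)-1-{4-[2-(allyloxy)-6-(1,3-dioxolan-2-yl)-4-methylphenoxy]-2-methoxyphenyl}-3-methylbutan-1-ol | CC(C)C[C@@H](O)c1ccc(Oc2c(OCC=C)cc(C)cc2C3OCCO3)cc1OC | intermediate
19 | sodium (1R)-1-{4-[2-(allyloxy)-6-(1,3-dioxolan-2-yl)-4-methylphenoxy]-2-methoxyphenyl}-3-methylbutan-1-olate | [Na+].CC(C)C[C@@H]([O-])c1ccc(Oc2c(OCC=C)cc(C)cc2C3OCCO3)cc1OC | intermediate (not isolated)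
20 | 2-[3-(allyloxy)-2-{3-methoxy-4-[(1R)-1-methoxy-3-methylbutyl]phenoxy}-5-methylphenyl]-1,3-dioxolane | CC(C)C[C@@H](OC)c1ccc(Oc2c(OCC=C)cc(C)cc2C3OCCO3)cc1OC | intermediate
21 | 3-(1,3-dioxolan-2-yl)-2-{3-methoxy-4-[(1R)-1-methoxy-3-methylbutyl]phenoxy}-5-methylphenol | CC(C)C[C@@H](OC)c1ccc(Oc2c(O)cc(C)cc2C3OCCO3)cc1OC | intermediate
22 | lithium 3-(1,3-dioxolan-2-yl)-2-{2-lithio-3-methoxy-4-[(1R)-1-methoxy-3-methylbutyl]phenoxy}-5-methylphenolate | CC(C)C[C@@H](OC)c1ccc(Oc2c(O[Li])cc(C)cc2C3OCCO3)c([Li])c1OC | intermediate (not isolated)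
23 | 6-[2-(1,3-dioxolan-2-yl)-6-hydroxy-4-methylphenoxy]-2-methoxy-3-[(1R)-1-methoxy-3-methylbutyl]benzoic acid | CC(C)C[C@@H](OC)c1ccc(Oc2c(O)cc(C)cc2C3OCCO3)c(C(=O)O)c1OC | intermediate (not isolated)
24 | 6-(2-formyl-6-hydroxy-4-methylphenoxy)-2-methoxy-3-[(1R)-1-methoxy-3-methylbutyl]benzoic acid | COc1c([C@@H](CC(C)C)OC)ccc(Oc2c(O)cc(C)cc2C=O)c1C(=O)O | target

Total step count: 14.
Longest linear sequence: 12 steps (steps 1–6 and 9–14 from creosol); the ynone branch (steps 7 and 8) joins at step 9.

Steps most likely to fail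

Step 9, the cycloaddition. The aryloxy diene is bulkier and less electron-rich than its 3-alkoxy relatives. The cycloaddition may therefore be outrun by protodesilylation of the ketene acetal or by oligomerisation of the ynone. The fallback makes the diaryl ether by nucleophilic aromatic substitution instead of by ring construction. Commercial 4-fluoro-2-methoxybenzaldehyde and i-BuMgBr (THF, 0 °C) should give 1-(4-fluoro-2-methoxyphenyl)-3-methylbutan-1-ol F1. Dess–Martin periodinane oxidises it to 1-(4-fluoro-2-methoxyphenyl)-3-methylbutan-1-one F2. Phenol 6 with K2CO3 in DMSO at 120 °C then displaces the fluoride para to the ketone. The fallback sets out from 6 and comes back to the route at 17, so steps 5, 6, 9 and 10 are bypassed.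

Step 14, the metalation and carboxylation. Metalation of the lithium phenoxide may stay incomplete or go to another ring position. Proton abstraction at the methoxy-bearing benzylic carbon could erode the configuration, and the base could attack the dioxolane. The fallback carries the stereocenter through the metalation as its lithium alkoxide, which cannot be deprotonated at carbon, and forms the methyl ether afterwards.
- It sets out from 18. Pd(PPh3)4 and morpholine remove the allyl group to give 3-(1,3-dioxolan-2-yl)-2-{4-[(1R)-1-hydroxy-3-methylbutyl]-3-methoxyphenoxy}-5-methylphenol F3.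
- i-Pr3SiCl and imidazole in DMF silylate only the phenol, giving (1R)-1-(4-{2-(1,3-dioxolan-2-yl)-4-methyl-6-[(triisopropylsilyl)oxy]phenoxy}-2-methoxyphenyl)-3-methylbutan-1-ol F4.
- n-BuLi (2.2 equiv, THF, −78 → 0 °C) forms the alkoxide and lithiates C1. CO2 and a cold, mildly acidic work-up give 6-{2-(1,3-dioxolan-2-yl)-4-methyl-6-[(triisopropylsilyl)oxy]phenoxy}-3-[(1R)-1-hydroxy-3-methylbutyl]-2-methoxybenzoic acid F5.
- NaH and MeI in THF methylate the alkoxide, while the sodium carboxylate is expected to stay unalkylated in this solvent. The product is 6-{2-(1,3-dioxolan-2-yl)-4-methyl-6-[(triisopropylsilyl)oxy]phenoxy}-2-methoxy-3-[(1R)-1-methoxy-3-methylbutyl]benzoic acid F6.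
- Bu4NF in THF removes the silyl group. The fallback comes back to the route at 23, which 1 M HCl in THF converts into 24 as in step 14.

Step 11, the asymmetric reduction. Hydride transfer to the electron-rich, ortho-substituted ketone may be slow, and the ortho methoxy group and the branched chain may lower the facial selectivity. The fallback replaces metal–ligand transfer hydrogenation by a Corey–Bakshi–Shibata reduction: (S)-2-methyl-CBS-oxazaborolidine (catalytic) with catecholborane in toluene at −78 °C. Facial selection then rests on the size difference between the aryl group and the CH2 of the side chain, and should again give the (R)-alcohol. Catecholborane leaves the allyl ether alone at this temperature. The fallback sets out from 17 and comes back at 18; no compound outside the list arises (F0).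

Further compounds
F1 | step 9 | 1-(4-fluoro-2-methoxyphenyl)-3-methylbutan-1-ol (racemic) | CC(C)CC(O)c1ccc(F)cc1OC
F2 | step 9 | 1-(4-fluoro-2-methoxyphenyl)-3-methylbutan-1-one | CC(C)CC(=O)c1ccc(F)cc1OC
F3 | step 14 | 3-(1,3-dioxolan-2-yl)-2-{4-[(1R)-1-hydroxy-3-methylbutyl]-3-methoxyphenoxy}-5-methylphenol | CC(C)C[C@@H](O)c1ccc(Oc2c(O)cc(C)cc2C3OCCO3)cc1OC
F4 | step 14 | (1R)-1-(4-{2-(1,3-dioxolan-2-yl)-4-methyl-6-[(triisopropylsilyl)oxy]phenoxy}-2-methoxyphenyl)-3-methylbutan-1-ol | CC(C)C[C@@H](O)c1ccc(Oc2c(O[Si](C(C)C)(C(C)C)C(C)C)cc(C)cc2C3OCCO3)cc1OC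
F5 | step 14 | 6-{2-(1,3-dioxolan-2-yl)-4-methyl-6-[(triisopropylsilyl)oxy]phenoxy}-3-[(1R)-1-hydroxy-3-methylbutyl]-2-methoxybenzoic acid | CC(C)C[C@@H](O)c1ccc(Oc2c(O[Si](C(C)C)(C(C)C)C(C)C)cc(C)cc2C3OCCO3)c(C(=O)O)c1OC
F6 | step 14 | 6-{2-(1,3-dioxolan-2-yl)-4-methyl-6-[(triisopropylsilyl)oxy]phenoxy}-2-methoxy-3-[(1R)-1-methoxy-3-methylbutyl]benzoic acid | CC(C)C[C@@H](OC)c1ccc(Oc2c(O[Si](C(C)C)(C(C)C)C(C)C)cc(C)cc2C3OCCO3)c(C(=O)O)c1OC
F0 | step 11 | none | none
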